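**Retrosynthetic overview**

1. Target 24 ⇐ diol lactone 21 by site-selective angeloylation of the allylic 2-OH.
2. 21 ⇐ 17 by ring expansion six → ten: the ring C8–O bond of a cyclic acetal/lactol is exchanged for C7–C8 (zinc-mediated allyl transfer from a (Z)-2-(bromomethyl)enoate), then 6,12-lactonisation.
3. 17 ⇐ 14 + 15 by one-pot ring-closing metathesis (six-membered acetal, fixes Z-C1=C10) and cross-metathesis (bromomethyl enoate).
4. 14 ⇐ 10 by trans-hydroalumination/iodination, Stille hydroxymethylation and acetylation (fixes C4=C5 with C-15 cis to C-6); 10 ⇐ 7 + acrolein (asymmetric alkynylation, C-6).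
5. 7 ⇐ (R)-2-vinyloxirane + acetylide (C-2) and acetal 3. Ring order: dihydropyran acetal → ten-membered carbocycle → γ-lactone.

Assumption: the acetal (anomeric) carbon of 7–18 is carried as both epimers and has no stereo mark in the SMILES, because it is destroyed in step 9; skeleton atoms are given germacrane numbers (C-1 to C-15).

**Step 1**
Reactants: 1 2-methylallylmagnesium chloride; 2 trimethyl orthoformate
Product: 3 4,4-dimethoxy-2-methylbut-1-ene
Conditions: Et2O/THF, reflux; aq. NH4Cl work-up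
Reagents that add atoms: none
Why: Bodroux–Chichibabin substitution of one methoxy group of the orthoester by the allylic Grignard reagent gives the β,γ-unsaturated aldehyde directly as its acetal, so the alkene cannot move into conjugation; no stereocentre is formed.

**Step 2**
Reactants: 4 (R)-2-vinyloxirane; 5 lithium acetylide–ethylenediamine complex
Product: 6 (S)-hex-1-en-5-yn-3-ol
Conditions: DMSO, rt; aq. NH4Cl work-up
Reagents that add atoms: none
Why: SN2 epoxide opening by acetylide at the unhindered CH2 leaves the epoxide stereocentre untouched, so it becomes C-3 of 6 (future C-2), the R→S change being only a change of CIP priorities.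

**Step 3**
Reactants: 6 (S)-hex-1-en-5-yn-3-ol; 3 4,4-dimethoxy-2-methylbut-1-ene
Product: 7 (3S)-3-[(1-methoxy-3-methylbut-3-en-1-yl)oxy]hex-1-en-5-yne
Conditions: 3 (4 equiv), PPTS (cat.), 5 Å molecular sieves, CH2Cl2, rt
Reagents that add atoms: none
Why: Acid-catalysed transacetalisation with excess 3 (methanol trapped by the sieves) gives the mixed acetal that brings in C-8, C-9, C-10 and C-14; the new acetal centre is unselective and is erased in step 9.

**Step 4**
Reactants: 7 (3S)-3-[(1-methoxy-3-methylbut-3-en-1-yl)oxy]hex-1-en-5-yne; 8 acrolein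
Product: 10 (3S,7S)-7-[(1-methoxy-3-methylbut-3-en-1-yl)oxy]nona-1,8-dien-4-yn-3-ol, via methylzinc acetylide 9 (not isolated)
Conditions: Me2Zn (3 equiv), ProPhenol ligand (10 mol%, enantiomer chosen for the 3S carbinol), Ph3PO (20 mol%), toluene, 0–4 °C, then 8
Reagents that add atoms: none
Why: Catalytic enantioselective alkynylzinc addition to an enal (Trost ProPhenol–zinc alkynylation) adds acetylide 9 to one carbonyl face of acrolein and sets the 3S carbinol (future C-6) by catalyst control, the acetal and the alkenes being inert.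

**Step 5**
Reactants: 10 (3S,7S)-7-[(1-methoxy-3-methylbut-3-en-1-yl)oxy]nona-1,8-dien-4-yn-3-ol
Product: 12 (3S,4Z,7S)-5-iodo-7-[(1-methoxy-3-methylbut-3-en-1-yl)oxy]nona-1,4,8-trien-3-ol, via cyclic alkenylalanate 11 (not isolated)
Conditions: NaAlH2(OCH2CH2OCH3)2 (Red-Al), THF, 0 °C → rt; then I2, THF, −78 °C; buffered work-up
Reagents that add atoms: iodine, II
Why: Hydroxyl-directed trans-hydroalumination of the propargylic alcohol through the five-membered alanate 11 and iodinolysis with retention (Red-Al/iodine sequence) put iodine on the distal carbon cis to the carbinol carbon, which fixes the future C4=C5 geometry (C-3 trans to C-6) while isolated alkenes and the acetal do not react.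

**Step 6**
Reactants: 12 (3S,4Z,7S)-5-iodo-7-[(1-methoxy-3-methylbut-3-en-1-yl)oxy]nona-1,4,8-trien-3-ol
Product: 13 (2Z,4S)-2-{(2S)-2-[(1-methoxy-3-methylbut-3-en-1-yl)oxy]but-3-en-1-yl}hexa-2,5-diene-1,4-diol
Conditions: Bu3SnCH2OH (1.5 equiv), Pd(PPh3)4 (5 mol%), toluene, 80 °C
Reagents that add atoms: (tributylstannyl)methanol, CCCC[Sn](CCCC)(CCCC)CO
Why: Migita–Kosugi–Stille coupling transfers CH2OH (C-15) with retention of alkene geometry, so C-15 ends cis to C-6 as in the target.

**Step 7**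
Reactants: 13 (2Z,4S)-2-{(2S)-2-[(1-methoxy-3-methylbut-3-en-1-yl)oxy]but-3-en-1-yl}hexa-2,5-diene-1,4-diol
Product: 14 (2Z,4S)-4-hydroxy-2-{(2S)-2-[(1-methoxy-3-methylbut-3-en-1-yl)oxy]but-3-en-1-yl}hexa-2,5-dien-1-yl acetate
Conditions: AcCl (1.05 equiv), 2,4,6-collidine, CH2Cl2, −78 °C
Reagents that add atoms: acetyl chloride, CC(Cl)=O
Why: Kinetic acylation of the primary allylic hydroxyl in preference to the hindered bis-allylic secondary one, under conditions (weakly acidic collidinium salt) that leave the mixed acetal intact.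

**Step 8**
Reactants: 14 (2Z,4S)-4-hydroxy-2-{(2S)-2-[(1-methoxy-3-methylbut-3-en-1-yl)oxy]but-3-en-1-yl}hexa-2,5-dien-1-yl acetate; 15 methyl 2-(bromomethyl)acrylate
Product: 17 methyl (2Z,4R,5Z)-6-(acetoxymethyl)-2-(bromomethyl)-4-hydroxy-7-[(2S)-6-methoxy-4-methyl-5,6-dihydro-2H-pyran-2-yl]hepta-2,5-dienoate, via ring-closed acetal 16 (not isolated)
Conditions: second-generation Hoveyda–Grubbs catalyst (10 mol%), 15 (6 equiv), 1,4-benzoquinone (10 mol%), CH2Cl2, 40 °C
Reagents that add atoms: none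
Why: Tandem olefin metathesis: ring-closing metathesis of the vinyl/methallyl pair closes the six-membered cyclic acetal and thereby fixes C1=C10 as Z, then cross-metathesis of the remaining vinyl carbinol with excess 15 gives the trisubstituted enoate with the ester trans to C-6 (thermodynamic geometry), larger-ring closures being disfavoured and benzoquinone suppressing Ru–H isomerisation.

**Step 9**
Reactants: 17 methyl (2Z,4R,5Z)-6-(acetoxymethyl)-2-(bromomethyl)-4-hydroxy-7-[(2S)-6-methoxy-4-methyl-5,6-dihydro-2H-pyran-2-yl]hepta-2,5-dienoate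
Product: 21 (2S,6R,7R,8R)-15-acetoxy-2,8-dihydroxygermacra-1(10),4,11(13)-trien-12,6-olide, via lactol 18 (not isolated), via open-chain allylzinc bromide 19 (not isolated), via triol ester 20 (not isolated)
Conditions: AcOH–H2O–THF (1:1:3), 35 °C; then NaHCO3/NH4Cl buffer, dilution to 0.003 M in THF–H2O, Zn dust, rt; then TsOH·H2O (0.2 equiv), rt
Reagents that add atoms: water, O
Why: Proposed new method: ring expansion of a six-membered lactol to a ten-membered carbocycle by intramolecular Barbier allylation – acid unmasks lactol 18, whose ring-chain tautomer (a Z-δ-hydroxy β,γ-enal present only in low stationary concentration, which disfavours oligomerisation and enal conjugation) is attacked at C-8 by C-7 of the allylzinc 19 formed by zinc insertion into the C–Br bond, so that the ring C8–O bond is replaced by C7–C8 and the five carbons C-3 to C-7 are inserted; the Zimmerman–Traxler chair with the ester trans to C-6 on the allylzinc and the C-9 chain equatorial gives the 7,8-syn relation (8R), addition on the alkene face that carries the C-5 tether with C6–H in the alkene plane (allylic 1,3-strain, product-like H-6/H-7 anti arrangement) gives 7R, and the freed 6-OH of 20 then closes the trans-fused γ-lactone under acid while the 8-OH stays free; the closest known reaction types are the aqueous zinc- or indium-mediated Barbier allylation of lactols with 2-(bromomethyl)acrylates and the Nozaki–Hiyama or Barbier macrocyclisation of open-chain formyl allylic bromides to germacranolides.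

**Step 10**
Reactants: 21 (2S,6R,7R,8R)-15-acetoxy-2,8-dihydroxygermacra-1(10),4,11(13)-trien-12,6-olide; 22 angelic acid
Product: 24 target CNP0129394.1, via mixed anhydride 23 (not isolated)
Conditions: 22 (1.2 equiv), 2,4,6-trichlorobenzoyl chloride, Et3N, toluene, rt; then 21, toluene, 50 °C (no DMAP)
Reagents that add atoms: none
Why: Yamaguchi-type mixed-anhydride esterification without DMAP avoids angelate-to-tiglate isomerisation, and the unhindered allylic 2-OH is acylated in preference to the 8-OH flanked by the ring-fusion methine C-7; no stereocentre is touched.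

**Compound list**

1 | 2-methylallylmagnesium chloride | C=C(C)C[Mg]Cl | starting material
2 | trimethyl orthoformate | COC(OC)OC | starting material
3 | 4,4-dimethoxy-2-methylbut-1-ene | C=C(C)CC(OC)OC | intermediate
4 | (R)-2-vinyloxirane | C=C[C@@H]1CO1 | starting material
5 | lithium acetylide–ethylenediamine complex | [Li+].[C-]#C.NCCN | starting material
6 | (S)-hex-1-en-5-yn-3-ol | C#CC[C@@H](C=C)O | intermediate
7 | (3S)-3-[(1-methoxy-3-methylbut-3-en-1-yl)oxy]hex-1-en-5-yne | C#CC[C@@H](C=C)OC(OC)CC(C)=C | intermediate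
8 | acrolein | C=CC=O | starting material
9 | methylzinc acetylide of 7 | C[Zn]C#CC[C@@H](C=C)OC(OC)CC(C)=C | intermediate
10 | (3S,7S)-7-[(1-methoxy-3-methylbut-3-en-1-yl)oxy]nona-1,8-dien-4-yn-3-ol | C=C[C@H](O)C#CC[C@@H](C=C)OC(OC)CC(C)=C | intermediate
11 | sodium cyclic alkenylalanate from trans-hydroalumination of 10 (Al bound to O-3 and C-5, two 2-methoxyethoxy ligands) | [Na+].COCCO[Al-]1(OCCOC)O[C@@H](C=C)C=C1C[C@@H](C=C)OC(OC)CC(C)=C | intermediate
12 | (3S,4Z,7S)-5-iodo-7-[(1-methoxy-3-methylbut-3-en-1-yl)oxy]nona-1,4,8-trien-3-ol | C=C[C@H](O)/C=C(\I)C[C@@H](C=C)OC(OC)CC(C)=C | intermediate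
13 | (2Z,4S)-2-{(2S)-2-[(1-methoxy-3-methylbut-3-en-1-yl)oxy]but-3-en-1-yl}hexa-2,5-diene-1,4-diol | C=C[C@H](O)/C=C(\CO)C[C@@H](C=C)OC(OC)CC(C)=C | intermediate
14 | (2Z,4S)-4-hydroxy-2-{(2S)-2-[(1-methoxy-3-methylbut-3-en-1-yl)oxy]but-3-en-1-yl}hexa-2,5-dien-1-yl acetate | C=C[C@H](O)/C=C(\COC(C)=O)C[C@@H](C=C)OC(OC)CC(C)=C | intermediate
15 | methyl 2-(bromomethyl)acrylate | C=C(CBr)C(=O)OC | starting material
16 | (2Z,4S)-4-hydroxy-2-{[(2S)-6-methoxy-4-methyl-5,6-dihydro-2H-pyran-2-yl]methyl}hexa-2,5-dien-1-yl acetate | C=C[C@H](O)/C=C(\COC(C)=O)C[C@H]1C=C(C)CC(OC)O1 | intermediate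
17 | methyl (2Z,4R,5Z)-6-(acetoxymethyl)-2-(bromomethyl)-4-hydroxy-7-[(2S)-6-methoxy-4-methyl-5,6-dihydro-2H-pyran-2-yl]hepta-2,5-dienoate | COC(=O)/C(CBr)=C/[C@H](O)/C=C(\COC(C)=O)C[C@H]1C=C(C)CC(OC)O1 | intermediate
18 | lactol: methyl (2Z,4R,5Z)-6-(acetoxymethyl)-2-(bromomethyl)-4-hydroxy-7-[(2S)-6-hydroxy-4-methyl-5,6-dihydro-2H-pyran-2-yl]hepta-2,5-dienoate | COC(=O)/C(CBr)=C/[C@H](O)/C=C(\COC(C)=O)C[C@H]1C=C(C)CC(O)O1 | intermediate
19 | open-chain allylzinc bromide: methyl (2Z,4R,5Z,8S,9Z)-6-(acetoxymethyl)-2-[(bromozincio)methyl]-4,8-dihydroxy-10-methyl-12-oxododeca-2,5,9-trienoate | COC(=O)/C(C[Zn]Br)=C/[C@H](O)/C=C(\COC(C)=O)C[C@H](O)/C=C(/C)CC=O | intermediate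
20 | methyl 2-[(1R,2R,3Z,6S,7Z,10R)-4-(acetoxymethyl)-2,6,10-trihydroxy-8-methylcyclodeca-3,7-dien-1-yl]acrylate | C=C(C(=O)OC)[C@H]1[C@H](O)/C=C(\COC(C)=O)C[C@H](O)/C=C(/C)C[C@H]1O | intermediate
21 | (2S,6R,7R,8R)-15-acetoxy-2,8-dihydroxygermacra-1(10),4,11(13)-trien-12,6-olide (1(10)Z; C-15 cis to C-6 on C4=C5; trans-fused lactone) | C=C1C(=O)O[C@@H]2/C=C(\COC(C)=O)C[C@H](O)/C=C(/C)C[C@@H](O)[C@@H]12 | intermediate
22 | angelic acid, (Z)-2-methylbut-2-enoic acid | C/C=C(/C)C(=O)O | starting material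
23 | angelic 2,4,6-trichlorobenzoic anhydride | C/C=C(/C)C(=O)OC(=O)c1c(Cl)cc(Cl)cc1Cl | intermediate
24 | CNP0129394.1: (2S,6R,7R,8R)-15-acetoxy-2-angeloyloxy-8-hydroxygermacra-1(10),4,11(13)-trien-12,6-olide | C=C1C(=O)O[C@@H]2/C=C(\COC(C)=O)C[C@H](OC(=O)/C(C)=C\C)/C=C(/C)C[C@@H](O)[C@@H]12 | target

**Step count and risks**

Total step count: 10. Longest linear sequence: 9 steps (steps 2–10, from 4); step 1 is a one-step side branch.

Steps most likely to fail:

Step 9 (the proposed ring expansion). The risks are protonolysis of the allylzinc before it finds the aldehyde, oligomerisation, and the C-7/C-8 diastereoselectivity. The fallback uses only known chemistry; it sets out from 17 and comes back at 20. Ethane-1,2-dithiol and BF3·OEt2 (CH2Cl2, −40 °C) open the cyclic acetal to the open-chain dithiolane diol F3. TESOTf/2,6-lutidine gives the bis(triethylsilyl) ether F4. MeI/CaCO3 in aqueous MeCN unmasks the discrete aldehyde F5. CrCl2 in THF at high dilution (Nozaki–Hiyama allylation of an open-chain formyl allylic bromide, the established way to close germacranolide rings) gives the ten-membered alcohol F6. HF·pyridine removes both silyl groups to give 20, which is lactonised with TsOH as in step 9.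

Step 10 (site-selective angeloylation of 2-OH beside 8-OH). The fallback sets out from 21 and comes back at 24. MnO2 (CH2Cl2) oxidises only the allylic 2-OH to the Z-enone F7. TESOTf/2,6-lutidine protects the 8-OH to give the silyl ether F8. CBS reduction (oxazaborolidine enantiomer chosen for 2S, catecholborane, −78 °C) returns the 2S alcohol F9 under reagent control. Angeloylation with 23 gives the silylated angelate F10, and HF·pyridine gives 24.

Step 4 (enantioselective alkynylation of acrolein, which polymerises easily and may give modest ee). The fallback sets out from 7 and comes back at 10. Lithiation of 7 (n-BuLi, THF, −78 °C) and addition to acrolein give the C-3-epimeric propargylic alcohols F1. MnO2 oxidises them to the alkynyl vinyl ketone F2. Midland reduction with the Alpine-Borane enantiomer chosen for the S carbinol gives 10.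

**Further compounds**

F1 | step 4 | (3RS,7S)-7-[(1-methoxy-3-methylbut-3-en-1-yl)oxy]nona-1,8-dien-4-yn-3-ol | C=CC(O)C#CC[C@@H](C=C)OC(OC)CC(C)=C
F2 | step 4 | (7S)-7-[(1-methoxy-3-methylbut-3-en-1-yl)oxy]nona-1,8-dien-4-yn-3-one | C=CC(=O)C#CC[C@@H](C=C)OC(OC)CC(C)=C
F3 | step 9 | methyl (2Z,4R,5Z,8S,9Z)-6-(acetoxymethyl)-2-(bromomethyl)-11-(1,3-dithiolan-2-yl)-4,8-dihydroxy-10-methylundeca-2,5,9-trienoate | COC(=O)/C(CBr)=C/[C@H](O)/C=C(\COC(C)=O)C[C@H](O)/C=C(/C)CC1SCCS1
F4 | step 9 | 4,8-bis(triethylsilyl) ether of F3 | COC(=O)/C(CBr)=C/[C@H](O[Si](CC)(CC)CC)/C=C(\COC(C)=O)C[C@H](O[Si](CC)(CC)CC)/C=C(/C)CC1SCCS1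
F5 | step 9 | methyl (2Z,4R,5Z,8S,9Z)-6-(acetoxymethyl)-2-(bromomethyl)-10-methyl-12-oxo-4,8-bis(triethylsilyloxy)dodeca-2,5,9-trienoate | COC(=O)/C(CBr)=C/[C@H](O[Si](CC)(CC)CC)/C=C(\COC(C)=O)C[C@H](O[Si](CC)(CC)CC)/C=C(/C)CC=O
F6 | step 9 | methyl 2-[(1R,2R,3Z,6S,7Z,10R)-4-(acetoxymethyl)-10-hydroxy-8-methyl-2,6-bis(triethylsilyloxy)cyclodeca-3,7-dien-1-yl]acrylate | C=C(C(=O)OC)[C@H]1[C@H](O[Si](CC)(CC)CC)/C=C(\COC(C)=O)C[C@H](O[Si](CC)(CC)CC)/C=C(/C)C[C@H]1O
F7 | step 10 | (6R,7R,8R)-15-acetoxy-8-hydroxy-2-oxogermacra-1(10),4,11(13)-trien-12,6-olide | C=C1C(=O)O[C@@H]2/C=C(\COC(C)=O)CC(=O)/C=C(/C)C[C@@H](O)[C@@H]12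
F8 | step 10 | 8-O-triethylsilyl ether of F7 | C=C1C(=O)O[C@@H]2/C=C(\COC(C)=O)CC(=O)/C=C(/C)C[C@@H](O[Si](CC)(CC)CC)[C@@H]12
F9 | step 10 | (2S,6R,7S,8R)-15-acetoxy-2-hydroxy-8-(triethylsilyloxy)germacra-1(10),4,11(13)-trien-12,6-olide | C=C1C(=O)O[C@@H]2/C=C(\COC(C)=O)C[C@H](O)/C=C(/C)C[C@@H](O[Si](CC)(CC)CC)[C@@H]12
F10 | step 10 | 8-O-triethylsilyl ether of 24 | C=C1C(=O)O[C@@H]2/C=C(\COC(C)=O)C[C@H](OC(=O)/C(C)=C\C)/C=C(/C)C[C@@H](O[Si](CC)(CC)CC)[C@@H]12
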